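**Retrosynthetic overview**
1. Target 20 ⇐ 19 by one hydrogenation (C=C saturation plus O‑benzyl hydrogenolysis); 19 ⇐ diacetate 17 + dodec‑1‑ene by cross‑metathesis (C4=C5).
2. 17 ⇐ 15 (MOM off, both OH acetylated); 15 ⇐ arylacetaldehyde 11 + allyl nucleophile: the C2–C3 bond is made by Brown asymmetric allylboration, which sets the only stereocentre.
3. 11 ⇐ allyl arene 9 (Lemieux–Johnson cleavage) ⇐ phenol 8 ⇐ aryl allyl ether 6 (aromatic Claisen rearrangement puts C1–C2 on the ring).
4. 6 ⇐ vanillin by O‑allylation, Baeyer–Villiger (CHO → OH) and O‑benzylation; the two phenol oxygens stay differentiated (MOM → OAc, Bn → OH).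
5. No ring is formed: the benzene ring is carried intact from vanillin.

Assumption: the stereocentre of the given SMILES is (R) (O > ArCH2 > alkyl > H) and the chain is numbered C1 (benzylic) to C15; "(+)-Ipc2BOMe" is (+)-B-methoxydiisopinocampheylborane made from (–)-α-pinene, COB([C@H]1C[C@H]2C[C@@H]([C@@H]1C)C2(C)C)[C@H]1C[C@H]2C[C@@H]([C@@H]1C)C2(C)C; 19 forms as an E/Z mixture and the major E isomer is drawn.

**Route**

Step 1
Reactants: 1 vanillin; 2 allyl bromide
Product: 3 4-(allyloxy)-3-methoxybenzaldehyde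
Conditions: K2CO3, DMF, 60 °C
Reagents that add atoms: none
Why: Williamson ether synthesis on the only acidic OH; the phenoxide is O‑alkylated cleanly by the allylic bromide.

Step 2
Reactants: 3 4-(allyloxy)-3-methoxybenzaldehyde
Product: 5 4-(allyloxy)-3-methoxyphenol, via aryl formate 4 (not isolated)
Conditions: mCPBA (1.2 equiv), CH2Cl2, 0 °C → rt; aq. NaHCO3 wash; then K2CO3 (cat.), MeOH, rt
Reagents that add atoms: 3-chloroperoxybenzoic acid (mCPBA), O=C(OO)c1cccc(Cl)c1
Why: Baeyer–Villiger (Dakin-type) oxidation: the electron-rich aryl group migrates to give the formate much faster than mCPBA epoxidises the electron-poor allyl ether alkene, and mild methanolysis frees the phenol.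

Step 3
Reactants: 5 4-(allyloxy)-3-methoxyphenol
Product: 6 1-(allyloxy)-4-(benzyloxy)-2-methoxybenzene
Conditions: BnBr, K2CO3, DMF, rt
Reagents that add atoms: benzyl bromide, BrCc1ccccc1
Why: Williamson ether synthesis puts the hydrogenolysable benzyl group on the oxygen that must end as the free 5‑OH.

Step 4
Reactants: 6 1-(allyloxy)-4-(benzyloxy)-2-methoxybenzene
Product: 8 2-allyl-4-(benzyloxy)-6-methoxyphenol, via ortho-dienone 7 (not isolated)
Conditions: N,N-diethylaniline, 195 °C, Ar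
Reagents that add atoms: none
Why: Aromatic Claisen [3,3]-sigmatropic rearrangement: one ortho position carries OMe and the para position OBn, so the allyl group can only end up at the free ortho carbon, and the dienone tautomerises to the phenol.

Step 5
Reactants: 8 2-allyl-4-(benzyloxy)-6-methoxyphenol
Product: 9 1-allyl-5-(benzyloxy)-3-methoxy-2-(methoxymethoxy)benzene
Conditions: MOMCl, iPr2NEt, CH2Cl2, 0 °C → rt
Reagents that add atoms: chloromethyl methyl ether (MOMCl), COCCl
Why: O‑alkylation of the phenol as its MOM acetal, which blocks lactol/benzofuran formation from the later ortho-hydroxy arylacetaldehyde and is orthogonal to the benzyl ether.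

Step 6
Reactants: 9 1-allyl-5-(benzyloxy)-3-methoxy-2-(methoxymethoxy)benzene
Product: 11 2-[5-(benzyloxy)-3-methoxy-2-(methoxymethoxy)phenyl]acetaldehyde, via vicinal diol 10 (not isolated)
Conditions: OsO4 (2 mol %), NaIO4 (4 equiv), 2,6-lutidine, 1,4-dioxane/H2O 3:1, rt; crude aldehyde used at once
Reagents that add atoms: osmium tetroxide, O=[Os](=O)(=O)=O; sodium periodate (terminal oxidant that re-supplies the oxygen), [Na+].[O-]I(=O)(=O)=O
Why: Lemieux–Johnson oxidation (dihydroxylation, then periodate glycol cleavage) removes the terminal CH2; 2,6-lutidine suppresses over-oxidation and the MOM, benzyl and methyl ethers are inert.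

Step 7
Reactants: 11 2-[5-(benzyloxy)-3-methoxy-2-(methoxymethoxy)phenyl]acetaldehyde; 12 allylmagnesium bromide
Product: 15 (2R)-1-[5-(benzyloxy)-3-methoxy-2-(methoxymethoxy)phenyl]pent-4-en-2-ol, via B-allyldiisopinocampheylborane 13 (not isolated), via homoallylic borinate 14 (not isolated)
Conditions: 12, (+)-Ipc2BOMe, Et2O, 0 °C → rt; then 11, Et2O, –78 °C; then 3 M NaOH, 30% H2O2, 0 °C → rt
Reagents that add atoms: none
Why: Brown asymmetric allylboration (carbonyl allylation): the allylborane carrying Ipc groups from (–)-α-pinene adds through a chair Zimmerman–Traxler transition state to the Re face of the aldehyde, faster than enolisation at –78 °C, and sets the (R) carbinol centre that no later step touches.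

Step 8
Reactants: 15 (2R)-1-[5-(benzyloxy)-3-methoxy-2-(methoxymethoxy)phenyl]pent-4-en-2-ol
Product: 16 4-(benzyloxy)-2-[(2R)-2-hydroxypent-4-en-1-yl]-6-methoxyphenol
Conditions: conc. HCl (cat.), MeOH, 40 °C
Reagents that add atoms: none
Why: Acid-catalysed transacetalisation cleaves the aryl MOM acetal, while the benzyl ether, the alkene and the non-benzylic secondary alcohol are unaffected.

Step 9
Reactants: 16 4-(benzyloxy)-2-[(2R)-2-hydroxypent-4-en-1-yl]-6-methoxyphenol
Product: 17 (2R)-1-[2-(acetyloxy)-5-(benzyloxy)-3-methoxyphenyl]pent-4-en-2-yl acetate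
Conditions: Ac2O (4 equiv), pyridine, DMAP (cat.), CH2Cl2, 0 °C → rt
Reagents that add atoms: acetic anhydride, CC(=O)OC(C)=O
Why: DMAP-catalysed acylation esterifies both the hindered phenol and the secondary alcohol with retention, since no bond to the stereocentre is broken.

Step 10
Reactants: 17 (2R)-1-[2-(acetyloxy)-5-(benzyloxy)-3-methoxyphenyl]pent-4-en-2-yl acetate; 18 dodec-1-ene
Product: 19 (2R,4E)-1-[2-(acetyloxy)-5-(benzyloxy)-3-methoxyphenyl]pentadec-4-en-2-yl acetate (E/Z mixture, E major)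
Conditions: Grubbs II (5 mol %), 18 (4 equiv), CH2Cl2, 40 °C
Reagents that add atoms: none
Why: Olefin cross-metathesis of two terminal alkenes, driven by loss of ethene and an excess of the cheap partner; the alkene geometry is irrelevant because it is hydrogenated next.

Step 11
Reactants: 19 (2R,4E)-1-[2-(acetyloxy)-5-(benzyloxy)-3-methoxyphenyl]pentadec-4-en-2-yl acetate
Product: 20 (2R)-1-[2-(acetyloxy)-5-hydroxy-3-methoxyphenyl]pentadecan-2-yl acetate (CNP0236046.1)
Conditions: H2 (1 atm), 10% Pd/C, EtOAc, rt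
Reagents that add atoms: none
Why: Heterogeneous catalytic hydrogenation saturates the alkene and hydrogenolyses the benzyl ether in one operation, while both acetates and the non-benzylic C–O stereocentre survive in neutral EtOAc.

**Compound list**
1 | vanillin (4-hydroxy-3-methoxybenzaldehyde) | COc1cc(C=O)ccc1O | starting material
2 | allyl bromide | C=CCBr | starting material
3 | 4-(allyloxy)-3-methoxybenzaldehyde | C=CCOc1ccc(C=O)cc1OC | intermediate
4 | 4-(allyloxy)-3-methoxyphenyl formate | C=CCOc1ccc(OC=O)cc1OC | intermediate (not isolated)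
5 | 4-(allyloxy)-3-methoxyphenol | C=CCOc1ccc(O)cc1OC | intermediate
6 | 1-(allyloxy)-4-(benzyloxy)-2-methoxybenzene | C=CCOc1ccc(OCc2ccccc2)cc1OC | intermediate
7 | 6-allyl-4-(benzyloxy)-2-methoxycyclohexa-2,4-dien-1-one (racemic) | C=CCC1C=C(OCc2ccccc2)C=C(OC)C1=O | intermediate (not isolated)
8 | 2-allyl-4-(benzyloxy)-6-methoxyphenol | C=CCc1cc(OCc2ccccc2)cc(OC)c1O | intermediate
9 | 1-allyl-5-(benzyloxy)-3-methoxy-2-(methoxymethoxy)benzene | C=CCc1cc(OCc2ccccc2)cc(OC)c1OCOC | intermediate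
10 | 3-[5-(benzyloxy)-3-methoxy-2-(methoxymethoxy)phenyl]propane-1,2-diol (racemic) | OCC(O)Cc1cc(OCc2ccccc2)cc(OC)c1OCOC | intermediate (not isolated)
11 | 2-[5-(benzyloxy)-3-methoxy-2-(methoxymethoxy)phenyl]acetaldehyde | O=CCc1cc(OCc2ccccc2)cc(OC)c1OCOC | intermediate
12 | allylmagnesium bromide | C=CC[Mg]Br | starting material
13 | B-allyldiisopinocampheylborane (Ipc groups from (–)-α-pinene, configured as in (+)-isopinocampheol) | C=CCB([C@H]1C[C@H]2C[C@@H]([C@@H]1C)C2(C)C)[C@H]1C[C@H]2C[C@@H]([C@@H]1C)C2(C)C | intermediate (not isolated)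
14 | (2R)-1-[5-(benzyloxy)-3-methoxy-2-(methoxymethoxy)phenyl]pent-4-en-2-yl diisopinocampheylborinate | C=CC[C@H](Cc1cc(OCc2ccccc2)cc(OC)c1OCOC)OB([C@H]1C[C@H]2C[C@@H]([C@@H]1C)C2(C)C)[C@H]1C[C@H]2C[C@@H]([C@@H]1C)C2(C)C | intermediate (not isolated)
15 | (2R)-1-[5-(benzyloxy)-3-methoxy-2-(methoxymethoxy)phenyl]pent-4-en-2-ol | C=CC[C@H](Cc1cc(OCc2ccccc2)cc(OC)c1OCOC)O | intermediate
16 | 4-(benzyloxy)-2-[(2R)-2-hydroxypent-4-en-1-yl]-6-methoxyphenol | C=CC[C@H](Cc1cc(OCc2ccccc2)cc(OC)c1O)O | intermediate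
17 | (2R)-1-[2-(acetyloxy)-5-(benzyloxy)-3-methoxyphenyl]pent-4-en-2-yl acetate | C=CC[C@H](Cc1cc(OCc2ccccc2)cc(OC)c1OC(C)=O)OC(C)=O | intermediate
18 | dodec-1-ene | CCCCCCCCCCC=C | starting material
19 | (2R,4E)-1-[2-(acetyloxy)-5-(benzyloxy)-3-methoxyphenyl]pentadec-4-en-2-yl acetate (E major, E/Z mixture) | CCCCCCCCCC/C=C/C[C@H](Cc1cc(OCc2ccccc2)cc(OC)c1OC(C)=O)OC(C)=O | intermediate
20 | (2R)-1-[2-(acetyloxy)-5-hydroxy-3-methoxyphenyl]pentadecan-2-yl acetate | CCCCCCCCCCCCC[C@H](Cc1cc(O)cc(OC)c1OC(C)=O)OC(C)=O | target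

**Totals**
Total step count: 11. Longest linear sequence: 11 steps (vanillin → 20; the route is linear).

**Three steps most likely to fail, with fallbacks**

Step 6 (oxidative cleavage). The arylacetaldehyde 11 is enolisable and can be over-oxidised or lost on isolation. The fallback is a redox detour that sets out from 9. Ozonolysis (O3, CH2Cl2/MeOH, –78 °C, Sudan Red 7B end point) with NaBH4 work-up gives the bench-stable alcohol 2-[5-(benzyloxy)-3-methoxy-2-(methoxymethoxy)phenyl]ethan-1-ol F1, which can be purified and stored. Dess–Martin periodinane with NaHCO3 in CH2Cl2 then gives the aldehyde under anhydrous conditions just before use, and the route is rejoined at 11.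

Step 7 (Brown allylation). Self-condensation of 11 or an ee below about 95% (to be checked on the Mosher ester of 15) would be the problem. The fallback replaces the allylation by a Claisen condensation and asymmetric hydrogenation, and sets out from 11.
- Pinnick oxidation (NaClO2, NaH2PO4, 2-methylbut-2-ene, tBuOH/H2O) gives 2-[5-(benzyloxy)-3-methoxy-2-(methoxymethoxy)phenyl]acetic acid F2.
- CDI in THF converts it into the acyl imidazolide 2-[5-(benzyloxy)-3-methoxy-2-(methoxymethoxy)phenyl]-1-(1H-imidazol-1-yl)ethan-1-one F3, which is not isolated.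
- Masamune–Brooks decarboxylative Claisen condensation with methyl potassium malonate, MgCl2 and Et3N gives the β-keto ester methyl 4-[5-(benzyloxy)-3-methoxy-2-(methoxymethoxy)phenyl]-3-oxobutanoate F4.
- Noyori hydrogenation (RuCl2[(S)-BINAP], H2 4–10 atm, MeOH, 50 °C) gives methyl (3S)-4-[5-(benzyloxy)-3-methoxy-2-(methoxymethoxy)phenyl]-3-hydroxybutanoate F5. The (3S) descriptor here is the same spatial arrangement as (R) in 15, and ≥97% ee is expected.
- TBSCl/imidazole in DMF gives the silyl ether methyl (3S)-4-[5-(benzyloxy)-3-methoxy-2-(methoxymethoxy)phenyl]-3-[(tert-butyldimethylsilyl)oxy]butanoate F6.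
- DIBAL-H in toluene at –78 °C gives the aldehyde (3S)-4-[5-(benzyloxy)-3-methoxy-2-(methoxymethoxy)phenyl]-3-[(tert-butyldimethylsilyl)oxy]butanal F7.
- Wittig methylenation (Ph3PCH3Br, KHMDS, THF, –78 → 0 °C) gives tert-butyl({(2R)-1-[5-(benzyloxy)-3-methoxy-2-(methoxymethoxy)phenyl]pent-4-en-2-yl}oxy)dimethylsilane F8.
- TBAF in THF removes the silyl group, and the route is rejoined at 15.

Step 10 (cross-metathesis). The risks are a statistical product mixture, alkene isomerisation with chain-shortened by-products, and difficult separation from docos-11-ene. The fallback builds the C5–C6 bond by hydroboration and alkyl–alkyl Suzuki coupling, and sets out from 17. 9-BBN in THF at rt gives the alkylborane (2R)-1-[2-(acetyloxy)-5-(benzyloxy)-3-methoxyphenyl]-5-(9-borabicyclo[3.3.1]nonan-9-yl)pentan-2-yl acetate F9, which is not isolated. Coupling with 1-bromodecane (Pd(OAc)2/PCy3, K3PO4·H2O, THF, rt) gives the saturated benzyl ether (2R)-1-[2-(acetyloxy)-5-(benzyloxy)-3-methoxyphenyl]pentadecan-2-yl acetate F10. Hydrogenolysis under the step 11 conditions (H2, Pd/C, EtOAc) then gives the target, so the route is rejoined at 20.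

**Further compounds**
F1 | step 6 | 2-[5-(benzyloxy)-3-methoxy-2-(methoxymethoxy)phenyl]ethan-1-ol | OCCc1cc(OCc2ccccc2)cc(OC)c1OCOC
F2 | step 7 | 2-[5-(benzyloxy)-3-methoxy-2-(methoxymethoxy)phenyl]acetic acid | OC(=O)Cc1cc(OCc2ccccc2)cc(OC)c1OCOC
F3 | step 7 | 2-[5-(benzyloxy)-3-methoxy-2-(methoxymethoxy)phenyl]-1-(1H-imidazol-1-yl)ethan-1-one | O=C(Cc1cc(OCc2ccccc2)cc(OC)c1OCOC)n1ccnc1
F4 | step 7 | methyl 4-[5-(benzyloxy)-3-methoxy-2-(methoxymethoxy)phenyl]-3-oxobutanoate | COC(=O)CC(=O)Cc1cc(OCc2ccccc2)cc(OC)c1OCOC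
F5 | step 7 | methyl (3S)-4-[5-(benzyloxy)-3-methoxy-2-(methoxymethoxy)phenyl]-3-hydroxybutanoate | COC(=O)C[C@H](Cc1cc(OCc2ccccc2)cc(OC)c1OCOC)O
F6 | step 7 | methyl (3S)-4-[5-(benzyloxy)-3-methoxy-2-(methoxymethoxy)phenyl]-3-[(tert-butyldimethylsilyl)oxy]butanoate | COC(=O)C[C@H](Cc1cc(OCc2ccccc2)cc(OC)c1OCOC)O[Si](C)(C)C(C)(C)C
F7 | step 7 | (3S)-4-[5-(benzyloxy)-3-methoxy-2-(methoxymethoxy)phenyl]-3-[(tert-butyldimethylsilyl)oxy]butanal | O=CC[C@H](Cc1cc(OCc2ccccc2)cc(OC)c1OCOC)O[Si](C)(C)C(C)(C)C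
F8 | step 7 | tert-butyl({(2R)-1-[5-(benzyloxy)-3-methoxy-2-(methoxymethoxy)phenyl]pent-4-en-2-yl}oxy)dimethylsilane | C=CC[C@H](Cc1cc(OCc2ccccc2)cc(OC)c1OCOC)O[Si](C)(C)C(C)(C)C
F9 | step 10 | (2R)-1-[2-(acetyloxy)-5-(benzyloxy)-3-methoxyphenyl]-5-(9-borabicyclo[3.3.1]nonan-9-yl)pentan-2-yl acetate | B1(CCC[C@H](Cc2cc(OCc3ccccc3)cc(OC)c2OC(C)=O)OC(C)=O)C2CCCC1CCC2
F10 | step 10 | (2R)-1-[2-(acetyloxy)-5-(benzyloxy)-3-methoxyphenyl]pentadecan-2-yl acetate | CCCCCCCCCCCCC[C@H](Cc1cc(OCc2ccccc2)cc(OC)c1OC(C)=O)OC(C)=O
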